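Ring B is cut at C5–C6 and C9–C10 as a Diels–Alder adduct. C19 (axial on C4) and C20 (axial on C10) face each other across ring A, so they are tied as a δ-lactone (C19–O–C20=O): the C5=C10 bond then lies in a temporary ring as a cis-dienophile. A hydroxymethyl triene brings C6–C9 with C17, C11 and C12. One cycloaddition builds ring B and sets C5 and C9; the lactone enolate then closes ring A at C10, and the lactone is reduced to the C19 alcohol and the C20 methyl group. The dienophile is a 5,5-disubstituted pentenolide made by iridium-catalysed tert-(hydroxy)prenylation and ring-closing metathesis.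

Key step: step 8

Numbering: labdane numbering of the target is used throughout. Ring A = C1–C5 and C10; ring B = C5–C10; side chain C11–C16 (C16 = lactone carbonyl, C15 = OCH2); C17 = CH2OH on C8; C18 = CH3 and C19 = CH2OH on C4; C20 = CH3 on C10.

Assumption: isoprene monoxide 2 is used as the racemate (the π-allyliridium pathway is enantioconvergent), and the ligand antipode that delivers (2R,3R)-4 is the one employed.

**Step 1**
Reactants: 1 3-[(tert-butyldimethylsilyl)oxy]propan-1-ol; 2 2-methyl-2-vinyloxirane (racemic)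
Product: 4 (2R,3R)-5-[(tert-butyldimethylsilyl)oxy]-2-ethenyl-2-methylpentane-1,3-diol, via aldehyde 3 (not isolated)
Conditions: [Ir(cod)Cl]2 (2.5 mol%), Tol-BINAP (5 mol%), 4-cyano-3-nitrobenzoic acid (10 mol%), allyl acetate (10 mol%), K3PO4 (5 mol%), THF, 60 °C
Reagents that add atoms: none
Why: Iridium-catalysed transfer-hydrogenative tert-(hydroxy)prenylation: 1 is dehydrogenated to aldehyde 3, which the σ-allyliridium species from 2 attacks through a closed chair-like transition state, so the anti (hydroxyl/hydroxymethyl) diastereomer should form and the chiral bisphosphine on iridium sets C3 and C4.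

**Step 2**
Reactants: 4 (2R,3R)-5-[(tert-butyldimethylsilyl)oxy]-2-ethenyl-2-methylpentane-1,3-diol
Product: 5 [(2R,3R)-5-[(tert-butyldimethylsilyl)oxy]-2-ethenyl-3-hydroxy-2-methylpentyl] prop-2-enoate
Conditions: acryloyl chloride (1.05 equiv), 2,4,6-collidine, CH2Cl2, −78 to −20 °C
Reagents that add atoms: acryloyl chloride C=CC(Cl)=O
Why: Kinetic O-acylation should take the primary C19 hydroxyl in preference to the secondary C3 hydroxyl next to the quaternary carbon.

**Step 3**
Reactants: 5 [(2R,3R)-5-[(tert-butyldimethylsilyl)oxy]-2-ethenyl-3-hydroxy-2-methylpentyl] prop-2-enoate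
Product: 6 (5R)-5-[(1R)-3-[(tert-butyldimethylsilyl)oxy]-1-hydroxypropyl]-5-methyl-5,6-dihydro-2H-pyran-2-one
Conditions: second-generation Grubbs catalyst (5 mol%), toluene, 80 °C
Reagents that add atoms: none
Why: Ring-closing metathesis of the acrylate with the homoallylically placed vinyl group should give the six-membered unsaturated lactone (C20=O, C10=C5) with loss of ethene; no stereocentre is touched.

**Step 4**
Reactants: 6 (5R)-5-[(1R)-3-[(tert-butyldimethylsilyl)oxy]-1-hydroxypropyl]-5-methyl-5,6-dihydro-2H-pyran-2-one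
Product: 7 (1R)-3-[(tert-butyldimethylsilyl)oxy]-1-[(3R)-3-methyl-6-oxo-3,6-dihydro-2H-pyran-3-yl]propyl 2,2-dimethylpropanoate
Conditions: pivaloyl chloride, pyridine, DMAP (cat.), CH2Cl2, 40 °C
Reagents that add atoms: pivaloyl chloride CC(C)(C)C(Cl)=O
Why: DMAP-catalysed acylation protects the C3 hydroxyl as a bulky, non-enolisable ester that survives the later enolate step and is cleaved by the hydride in step 12.

**Step 5**
Reactants: 7 (1R)-3-[(tert-butyldimethylsilyl)oxy]-1-[(3R)-3-methyl-6-oxo-3,6-dihydro-2H-pyran-3-yl]propyl 2,2-dimethylpropanoate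
Product: 8 (1R)-3-bromo-1-[(3R)-3-methyl-6-oxo-3,6-dihydro-2H-pyran-3-yl]propyl 2,2-dimethylpropanoate
Conditions: Ph3PBr2 (1.5 equiv), CH2Cl2, 0 °C to rt
Reagents that add atoms: triphenylphosphine dibromide BrP(Br)(c1ccccc1)(c1ccccc1)c1ccccc1
Why: Direct conversion of a primary silyl ether into the bromide (silyl transfer to bromide, then SN2 displacement of the alkoxyphosphonium at C1) should leave the ester, the lactone and both stereocentres untouched.

**Step 6**
Reactants: 9 prop-2-yn-1-ol
Product: 11 (2Z)-2-ethenyl-3-iodoprop-2-en-1-ol, via magnesium chelate 10 (not isolated)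
Conditions: vinylmagnesium bromide (3 equiv), CuI (10 mol%), THF, −10 °C to rt; then I2, −78 to 0 °C
Reagents that add atoms: vinylmagnesium bromide C=C[Mg]Br; iodine II
Why: Copper-catalysed anti carbomagnesiation of the propargylic alkoxide places vinyl on the internal carbon and magnesium cis to the CH2O group in chelate 10, and iodinolysis with retention gives the Z vinyl iodide.

**Step 7**
Reactants: 11 (2Z)-2-ethenyl-3-iodoprop-2-en-1-ol
Product: 12 (2Z)-2-ethenylpenta-2,4-dien-1-ol
Conditions: tributyl(vinyl)stannane, Pd2(dba)3 (2.5 mol%), AsPh3 (10 mol%), CuI (10 mol%), NMP, rt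
Reagents that add atoms: tributyl(vinyl)stannane CCCC[Sn](CCCC)(CCCC)C=C
Why: Stille coupling proceeds with retention of alkene geometry, so the new vinyl group (C11=C12) should stay cis to the hydroxymethyl group and trans to the C6=C7 vinyl group.

**Step 8**
Reactants: 8 (1R)-3-bromo-1-[(3R)-3-methyl-6-oxo-3,6-dihydro-2H-pyran-3-yl]propyl 2,2-dimethylpropanoate; 12 (2Z)-2-ethenylpenta-2,4-dien-1-ol
Product: 13 (1R)-3-bromo-1-[8-ethenyl-7-(hydroxymethyl)-4-methyl-1-oxo-3,4,4a,5,8,8a-hexahydro-1H-isochromen-4-yl]propyl 2,2-dimethylpropanoate (cis-fused; H-4a/H-8/H-8a mutually cis; side chain on C4 cis to H-4a)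
Conditions: 12 (3 equiv), BHT (1 mol%), CH2Cl2, 15 kbar, 40 °C
Reagents that add atoms: none
Why: Concerted, asynchronous normal-demand Diels–Alder cycloaddition under high pressure (closest known type: additions of acyclic 1-substituted dienes to 5,6-dihydropyran-2-ones and 4,4-disubstituted cyclohexenones), in which the unsubstituted terminus C6 bonds to the lactone β-carbon C5 and the vinyl-bearing terminus C9 to the α-carbon C10. Ring B is the only ring closed, by suprafacial [4+2] addition on both partners. C5 and C10 come out cis because the lactone holds the dienophile cis, and the face is set by C4: the diene should add anti to the pseudoaxial pivaloyloxy-bromopropyl chain and syn to the methyl group. C9 follows from the triene geometry (vinyl outside) together with the endo position of the lactone carbonyl (Alder rule), which a hydrogen bond from the C17 hydroxyl should reinforce; C10 forms as an enolisable CH and is fixed only in step 9. The step needs regioselectivity (the conjugating vinyl group on C9 gives the "ortho" orientation), endo selectivity (the lactone ring forces C4 and C20 onto the same side) and site selectivity within the triene (the other diene unit would need the hydroxymethyl group inside its s-cis form).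

**Step 9**
Reactants: 13 Diels–Alder adduct (cis-fused bromo lactone)
Product: 15 3-O-pivaloyl-17-hydroxy-13,14,15,16-tetranorlabda-7,11-dien-20,19-olide (trans-decalin with a C19–O–C20(=O) bridge from C4 to C10; configuration as in 25), via dipotassium enolate 14 (not isolated)
Conditions: KN(SiMe3)2 (2.2 equiv), THF, −78 to 0 °C
Reagents that add atoms: none
Why: Intramolecular 6-exo-tet alkylation of the lactone enolate by the primary bromide closes ring A; the chain on C4 can reach C10 only from its own face, so C1 enters cis to H-5 and the quaternary centre forms with C20 axial (trans-decalin).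

**Step 10**
Reactants: 15 tricyclic allylic alcohol
Product: 16 17-oxo-3-O-pivaloyl-13,14,15,16-tetranorlabda-7,11-dien-20,19-olide (enal)
Conditions: TEMPO (10 mol%), PhI(OAc)2 (1.1 equiv), CH2Cl2, rt
Reagents that add atoms: none
Why: Oxoammonium oxidation is selective for the primary allylic alcohol and stops at the aldehyde.

**Step 11**
Reactants: 16 enal
Product: 19 17-oxo-3-O-pivaloyl-13,14,15,16-tetranorlabd-11-en-20,19-olide (formyl group equatorial; 8-H on the face of C20), via silyl enol ether 17 (not isolated), via aldehyde epimer mixture 18 (not isolated)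
Conditions: [(Ph3P)CuH]6 (1 mol%), PhMe2SiH (1.5 equiv), toluene, rt; then 1 M HCl, THF; then DBU, CH2Cl2, rt
Reagents that add atoms: none
Why: Copper hydride 1,4-reduction of the enal leaves the isolated vinyl group and the esters alone, and base equilibration should place the C8 formyl group equatorial, because the axial epimer is 1,3-diaxial to the C20 lactone carbon.

**Step 12**
Reactants: 19 equatorial aldehyde lactone
Product: 20 13,14,15,16-tetranorlabd-11-ene-3,17-diol 20,19-lactol (19,20-epoxy-20-hydroxy; mixture at C20)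
Conditions: (i-Bu)2AlH (6 equiv), CH2Cl2, −78 to −40 °C; Rochelle salt work-up
Reagents that add atoms: none
Why: The aluminium hydride reduces the aldehyde to the C17 alcohol, cleaves the pivalate and stops at the lactol because the tetrahedral aluminium hemiacetal of the hindered bridged lactone persists at low temperature.

**Step 13**
Reactants: 20 lactol triol
Product: 22 (3R,4R,5S,8S,9R,10S)-13,14,15,16-tetranorlabd-11-ene-3,17,19-triol, via hydrazone 21 (not isolated)
Conditions: N2H4·H2O, KOH, diethylene glycol, 130 °C then 200 °C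
Reagents that add atoms: none
Why: Wolff–Kishner reduction of the ring-opened hydroxy aldehyde turns C20 into the angular methyl group and frees the C19 hydroxyl; no stereocentre is involved.

**Step 14**
Reactants: 22 vinyl triol; 23 3-bromofuran-2(5H)-one
Product: 25 14-deoxy-17-hydroxyandrographolide, via alkylborane 24 (not isolated)
Conditions: 9-BBN-H (5 equiv), THF, rt; then 23, PdCl2(dppf) (10 mol%), AsPh3 (10 mol%), K3PO4 (3 M aq.), DMF, rt
Reagents that add atoms: none
Why: Anti-Markovnikov hydroboration puts boron on C12 (the hydroxyls are borylated only transiently), and B-alkyl Suzuki–Miyaura coupling with the α-bromo butenolide forms the C12–C13 bond with the double bond already in the ring.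

**Compound list**
1 | 3-[(tert-butyldimethylsilyl)oxy]propan-1-ol | OCCCO[Si](C)(C)C(C)(C)C | starting material
2 | 2-methyl-2-vinyloxirane (racemic) | CC1(CO1)C=C | starting material
3 | 3-[(tert-butyldimethylsilyl)oxy]propanal | O=CCCO[Si](C)(C)C(C)(C)C | intermediate
4 | (2R,3R)-5-[(tert-butyldimethylsilyl)oxy]-2-ethenyl-2-methylpentane-1,3-diol | C[C@]([C@H](O)CCO[Si](C)(C)C(C)(C)C)(CO)C=C | intermediate
5 | [(2R,3R)-5-[(tert-butyldimethylsilyl)oxy]-2-ethenyl-3-hydroxy-2-methylpentyl] prop-2-enoate | C[C@]([C@H](O)CCO[Si](C)(C)C(C)(C)C)(COC(=O)C=C)C=C | intermediate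
6 | (5R)-5-[(1R)-3-[(tert-butyldimethylsilyl)oxy]-1-hydroxypropyl]-5-methyl-5,6-dihydro-2H-pyran-2-one | O=C1C=C[C@](C)(CO1)[C@H](O)CCO[Si](C)(C)C(C)(C)C | intermediate
7 | (1R)-3-[(tert-butyldimethylsilyl)oxy]-1-[(3R)-3-methyl-6-oxo-3,6-dihydro-2H-pyran-3-yl]propyl 2,2-dimethylpropanoate | O=C1C=C[C@](C)(CO1)[C@H](OC(=O)C(C)(C)C)CCO[Si](C)(C)C(C)(C)C | intermediate
8 | (1R)-3-bromo-1-[(3R)-3-methyl-6-oxo-3,6-dihydro-2H-pyran-3-yl]propyl 2,2-dimethylpropanoate | O=C1C=C[C@](C)(CO1)[C@H](OC(=O)C(C)(C)C)CCBr | intermediate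
9 | prop-2-yn-1-ol | C#CCO | starting material
10 | 4-ethenyl-2,5-dihydro-1,2-oxamagnesole (cyclic alkoxy vinylmagnesium chelate) | C=CC1=C[Mg]OC1 | intermediate
11 | (2Z)-2-ethenyl-3-iodoprop-2-en-1-ol | OC/C(C=C)=C\I | intermediate
12 | (2Z)-2-ethenylpenta-2,4-dien-1-ol | OC/C(C=C)=C\C=C | intermediate
13 | Diels–Alder adduct: cis-fused hexahydroisochromen-1-one carrying 4-methyl, 4-[(1R)-3-bromo-1-(pivaloyloxy)propyl], 7-hydroxymethyl and 8-ethenyl groups; H-4a, H-8 and H-8a mutually cis, side chain on C4 cis to H-4a | C[C@@]1(COC(=O)[C@@H]2[C@H](C=C)C(CO)=CC[C@H]12)[C@H](OC(=O)C(C)(C)C)CCBr | intermediate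
14 | dipotassium salt of 13 (lactone enolate at C10, alkoxide at C17) | C[C@@]1(COC([O-])=C2[C@H](C=C)C(C[O-])=CC[C@H]12)[C@H](OC(=O)C(C)(C)C)CCBr.[K+].[K+] | intermediate
15 | 3-O-pivaloyl-17-hydroxy-13,14,15,16-tetranorlabda-7,11-dien-20,19-olide (trans-decalin, lactone bridge C4 to C10, 9-vinyl equatorial) | C[C@@]12COC(=O)[C@]3(CC[C@H]1OC(=O)C(C)(C)C)[C@H](C=C)C(CO)=CC[C@H]23 | intermediate
16 | 17-oxo-3-O-pivaloyl-13,14,15,16-tetranorlabda-7,11-dien-20,19-olide | C[C@@]12COC(=O)[C@]3(CC[C@H]1OC(=O)C(C)(C)C)[C@H](C=C)C(C=O)=CC[C@H]23 | intermediate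
17 | dimethyl(phenyl)silyl enol ether of 19 (C8=C17) | C[C@@]12COC(=O)[C@]3(CC[C@H]1OC(=O)C(C)(C)C)[C@H](C=C)C(=CO[Si](C)(C)c4ccccc4)CC[C@H]23 | intermediate
18 | 17-oxo-3-O-pivaloyl-13,14,15,16-tetranorlabd-11-en-20,19-olide, mixture of C8 epimers | C[C@@]12COC(=O)[C@]3(CC[C@H]1OC(=O)C(C)(C)C)[C@H](C=C)C(C=O)CC[C@H]23 | intermediate
19 | 17-oxo-3-O-pivaloyl-13,14,15,16-tetranorlabd-11-en-20,19-olide, formyl equatorial, 8-H on the C20 face | C[C@@]12COC(=O)[C@]3(CC[C@H]1OC(=O)C(C)(C)C)[C@H](C=C)[C@@H](C=O)CC[C@H]23 | intermediate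
20 | 13,14,15,16-tetranorlabd-11-ene-3,17-diol 20,19-lactol (anomer mixture) | C[C@@]12COC(O)[C@]3(CC[C@H]1O)[C@H](C=C)[C@@H](CO)CC[C@H]23 | intermediate
21 | C20 hydrazone of the ring-opened lactol (3,17,19-triol) | C[C@]1(CO)[C@H]2CC[C@H](CO)[C@@H](C=C)[C@]2(C=NN)CC[C@H]1O | intermediate
22 | (3R,4R,5S,8S,9R,10S)-13,14,15,16-tetranorlabd-11-ene-3,17,19-triol | C[C@]1(CO)[C@H]2CC[C@H](CO)[C@@H](C=C)[C@]2(C)CC[C@H]1O | intermediate
23 | 3-bromofuran-2(5H)-one | BrC1=CCOC1=O | starting material
24 | C12 B-alkyl-9-borabicyclo[3.3.1]nonane of 22 with the three hydroxyls as O-borinates | C[C@]1(COB%10C%11CCCC%10CCC%11)[C@H]2CC[C@H](COB%10C%11CCCC%10CCC%11)[C@@H](CCB%10C%11CCCC%10CCC%11)[C@]2(C)CC[C@H]1OB%10C%11CCCC%10CCC%11 | intermediate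
25 | 14-deoxy-17-hydroxyandrographolide, 3-{2-[(1R,2S,4aS,5R,6R,8aS)-6-hydroxy-2,5-bis(hydroxymethyl)-5,8a-dimethyldecahydronaphthalen-1-yl]ethyl}furan-2(5H)-one | C[C@]1(CO)[C@H]2CC[C@H](CO)[C@@H](CCC3=CCOC3=O)[C@]2(C)CC[C@H]1O | target

Total step count: 14. Longest linear sequence: 12 steps (steps 1–5 and 8–14).

**Steps most likely to fail**

Step 8. The pentenolide, hindered at its γ-carbon, may react too slowly, so that the triene polymerises first, or endo and facial selectivity may erode. The fallback sets out from 8 and activates the dienophile with a removable halogen. Bromination and dehydrobromination (Br2, CH2Cl2, 0 °C; then Et3N) should give the α-bromo pentenolide (1R)-3-bromo-1-[(3R)-5-bromo-3-methyl-6-oxo-3,6-dihydro-2H-pyran-3-yl]propyl 2,2-dimethylpropanoate F1, a more electron-poor dienophile. Cycloaddition with 12 should then give the C10-bromo adduct F2 with the same sense at C5 and C9. Zinc dust in acetic acid removes the bromine through the zinc enolate and comes back at 13; either C10 epimer serves, since step 9 passes through the enolate.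

Step 13. Hydrazone formation at the neopentyl lactol carbon may be incomplete, or the vinyl double bond may migrate in hot alkali. The fallback sets out from 20: condensation with 4-methylbenzenesulfonohydrazide (EtOH, 60 °C) should give the tosylhydrazone F3, and reduction with catecholborane followed by NaOAc·3H2O (CHCl3, reflux) passes through the diazene, loses dinitrogen under near-neutral conditions and comes back at 22.

Step 14. The bromobutenolide may decompose under the basic coupling conditions, or transmetallation of the polyborylated alkylborane may be slow. The fallback sets out from 22 (through 24) and couples with a robust aromatic partner. 3-Bromofuran is lithiated at C2 (LDA, THF, −78 °C) and silylated (Me3SiCl) to 3-bromo-2-(trimethylsilyl)furan F4. B-alkyl Suzuki–Miyaura coupling of 24 with F4 under the step 14 conditions should give the 2-silyl-3-alkylfuran F5. Sensitised photooxygenation (O2, tetraphenylporphyrin, hν, CH2Cl2, −78 °C), in which the silyl-bearing carbon becomes the carbonyl carbon, should give the 5-hydroxybutenolide F6. Reduction with NaBH4 (MeOH, 0 °C) and lactonisation comes back at 25.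

**Further compounds**
F1 | step 8 | (1R)-3-bromo-1-[(3R)-5-bromo-3-methyl-6-oxo-3,6-dihydro-2H-pyran-3-yl]propyl 2,2-dimethylpropanoate | O=C1C(Br)=C[C@](C)(CO1)[C@H](OC(=O)C(C)(C)C)CCBr
F2 | step 8 | 8a-bromo analogue of adduct 13 (bromine at C10, cis to H-4a) | C[C@@]1(COC(=O)[C@]2(Br)[C@H](C=C)C(CO)=CC[C@H]12)[C@H](OC(=O)C(C)(C)C)CCBr
F3 | step 13 | C20 4-methylbenzenesulfonylhydrazone of the ring-opened lactol 20 | C[C@]1(CO)[C@H]2CC[C@H](CO)[C@@H](C=C)[C@]2(C=NNS(=O)(=O)c3ccc(C)cc3)CC[C@H]1O
F4 | step 14 | 3-bromo-2-(trimethylsilyl)furan | C[Si](C)(C)c1occc1Br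
F5 | step 14 | 15,16-epoxy-16-(trimethylsilyl)labda-13(16),14-diene-3,17,19-triol (2-silyl-3-alkylfuran, configuration as in 25) | C[C@]1(CO)[C@H]2CC[C@H](CO)[C@@H](CCc3ccoc3[Si](C)(C)C)[C@]2(C)CC[C@H]1O
F6 | step 14 | 15-hydroxy derivative of 25 (3-alkyl-5-hydroxyfuran-2(5H)-one, mixture at C15) | C[C@]1(CO)[C@H]2CC[C@H](CO)[C@@H](CCC3=CC(O)OC3=O)[C@]2(C)CC[C@H]1O
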